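C4 of cyclohexanone ring C (C1 ketone, C2, C3, C4, C5 bearing O, C6) is quaternary: it carries aryl ring A, bonded through the carbon ortho to the ring A oxygen, and an E-acrylamide. With ring C these are two 4-hydroxycinnamoyl groups on N1 (ring A side) and N8 (ring C side) of one spermidine, and the ring A oxygen is bonded to C5 (dihydrofuran ring B).
Last operations: Boc removal from N4 and addition of two hydrogens to C2=C3 of the ring C enone.
Key disconnections: O–C5 (oxa-Michael, ring B) and C4–aryl (oxidative ortho–para coupling, 20-membered ring D). They lead back to an open-chain N1,N8-diacyl-N4-Boc-spermidine with the N8-side phenol free and the N1-side phenol silylated.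
The diamide comes from spermidine, with N1 and N4 tied up for a time as the formaldehyde aminal (N8 acylated first, N1 second, N4 Boc last), and from two N-hydroxysuccinimide esters of 4-hydroxycinnamic acid.
Order of ring formation: ring D together with the dearomatisation that creates ring C, then ring B; ring A is present from the start.

Key step: step 7

Assumption: the sense of induction of the amine–thiourea on this macrocyclic dienone cannot be derived from simpler cases, so the quinine-derived catalyst is written, and its quinidine-derived pseudo-enantiomer takes its place if the other enone arm is attacked.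

Step 1
Reactants: 1 (E)-4-hydroxycinnamic acid
Product: 2 N-succinimidyl (E)-4-hydroxycinnamate
Conditions: N-hydroxysuccinimide, DCC, THF, 0 °C to rt
Reagents that add atoms: N-hydroxysuccinimide, O=C1CCC(=O)N1O
Why: Carbodiimide esterification in which the acidic N–OH group traps the O-acylisourea much faster than the phenol does, so the phenol needs no protection.

Step 2
Reactants: 2 N-succinimidyl (E)-4-hydroxycinnamate
Product: 3 N-succinimidyl (E)-4-(tert-butyldimethylsilyloxy)cinnamate
Conditions: TBSOTf, 2,6-lutidine, CH2Cl2, 0 °C
Reagents that add atoms: tert-butyldimethylsilyl trifluoromethanesulfonate (TBSOTf), CC(C)(C)[Si](C)(C)OS(=O)(=O)C(F)(F)F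
Why: O-silylation of a phenol with a silyl triflate and a hindered, non-nucleophilic pyridine base, which should leave the active ester untouched.

Step 3
Reactants: 4 spermidine
Product: 5 1-(4-aminobutyl)hexahydropyrimidine
Conditions: 37% aq HCHO (1.0 equiv), H2O, 0 °C to rt
Reagents that add atoms: formaldehyde, C=O
Why: Aminal formation in which the 1,3-diamine part (N1 and N4) takes up one formaldehyde as the six-membered ring, which is favoured over the seven-membered alternative and leaves N8 as the only primary amine.

Step 4
Reactants: 5 1-(4-aminobutyl)hexahydropyrimidine; 2 N-succinimidyl (E)-4-hydroxycinnamate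
Product: 6 (E)-N-[4-(hexahydropyrimidin-1-yl)butyl]-4-hydroxycinnamamide
Conditions: 2 (0.95 equiv) added slowly to 5, THF/DMF, −20 to 0 °C
Reagents that add atoms: none
Why: Aminolysis of an active ester, in which the unhindered primary N8 should outrun the less basic secondary ring N–H, N4 is tertiary, and the phenol is not acylated by an ester of this reactivity.

Step 5
Reactants: 6 (E)-N-[4-(hexahydropyrimidin-1-yl)butyl]-4-hydroxycinnamamide
Product: 7 N8-[(E)-4-hydroxycinnamoyl]spermidine
Conditions: malonic acid (3 equiv), pyridine, EtOH, reflux
Reagents that add atoms: none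
Why: Aminal cleavage driven by a Knoevenagel condensation, in which malonic acid drains formaldehyde from the ring–chain equilibrium under almost neutral conditions that spare the amide, the alkene and the phenol.

Step 6
Reactants: 7 N8-[(E)-4-hydroxycinnamoyl]spermidine; 3 N-succinimidyl (E)-4-(tert-butyldimethylsilyloxy)cinnamate
Product: 9 N8-[(E)-4-hydroxycinnamoyl]-N1-[(E)-4-(tert-butyldimethylsilyloxy)cinnamoyl]-N4-Boc-spermidine, via N4-unprotected diamide 8 (not isolated)
Conditions: 3 (1.0 equiv) added over 1 h, DMF/CH2Cl2, −20 °C; then i-Pr2NEt, Boc2O (1.1 equiv), 0 °C to rt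
Reagents that add atoms: di-tert-butyl dicarbonate (Boc2O), CC(C)(C)OC(=O)OC(=O)OC(C)(C)C
Why: Chemoselective aminolysis of the active ester by primary N1 in preference to secondary N4 at low temperature, followed in the same flask by carbamate formation at the only basic nitrogen left, without DMAP so that the phenol stays free.

Step 7
Reactants: 9 N8-[(E)-4-hydroxycinnamoyl]-N1-[(E)-4-(tert-butyldimethylsilyloxy)cinnamoyl]-N4-Boc-spermidine
Product: 12 (4S,5R)-N-Boc macrocyclic enone, via macrocyclic silyloxy dienone 10 (not isolated), via macrocyclic hydroxy dienone 11 (not isolated)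
Conditions: PhI(OCOCF3)2 (1.05 equiv, added over 3 h), solid NaHCO3 (5 equiv), (CF3)2CHOH/CH2Cl2 1:1, 0.5 mM, −20 °C; cold filtration, concentration; then 1-[3,5-bis(trifluoromethyl)phenyl]-3-[(8α,9S)-6'-methoxycinchonan-9-yl]thiourea (20 mol%), powdered KHF2 (3 equiv), toluene/CH2Cl2 4:1, −40 °C, PFA vessel; cold filtration through silica, used at once
Reagents that add atoms: none
Why: Proposed new method: the free phenol of 9 displaces a trifluoroacetate on the trivalent iodine and loses PhI, the phenoxenium-type ring so formed is attacked at its para carbon (the future C4) by the carbon ortho to the silyloxy group of the other ring, and proton loss restores that arene and leaves the prochiral 4-aryl-4-alkenyl dienone 10. After the change to a non-polar solvent KHF2 stays undissolved, so fluoride should reach the silyl ether only as the hydrofluoride of the catalyst quinuclidine held by its thiourea, and phenol 11 is then set free beside the only base in solution, the chiral one, which guides its addition to C5. The closest known reaction types are the hypervalent-iodine ortho–para phenol–arene coupling that closes seven-membered rings to 4-aryl dienones, the amine–thiourea-catalysed desymmetrising oxa-Michael addition to 4,4-disubstituted cyclohexadienones, and the transport of solid alkali fluoride into solution by chiral ureas; joining them in one enantioselective macrocyclising operation is new. The 20-membered ring D closes by intramolecular electrophilic aromatic substitution under high dilution, helped by stacking of the two flat E-cinnamoyl arms in the fluoroalcohol, and ring B closes by a 5-exo-trig oxa-Michael addition. C4 and C5 become stereocentres in the same event: the catalyst picks one of the two enantiotopic enone arms and thereby fixes both absolute configurations, while the five-membered ring allows only the cis fusion with the aryl group on C4 and the oxygen on C5 on one face. The step needs oxidation of one ring only, which the single free phenol secures; one site on the nucleophilic ring, secured because its para position is blocked and its two ortho carbons are equivalent; and no capture by other nucleophiles, secured by the E alkenes that hold amide O and N away from C4, by the non-nucleophilic fluoroalcohol, and by NaHCO3, which shields the Boc group and the later amine catalyst from CF3CO2H.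

Step 8
Reactants: 12 (4S,5R)-N-Boc macrocyclic enone
Product: 13 (4S,5R)-N-Boc macrocyclic ketone
Conditions: [(Ph3P)CuH]6 (0.35 equiv), H2O (5 equiv), degassed toluene, 0 °C to rt
Reagents that add atoms: none
Why: Copper hydride conjugate reduction, in which the soft hydride adds to C3 of the ketone-conjugated alkene while the two unsaturated secondary amides are far poorer acceptors, water protonates the copper enolate at C2, and the two arms at C4 now differ, so a retro-oxa-Michael opening can no longer racemise the material.

Step 9
Reactants: 13 (4S,5R)-N-Boc macrocyclic ketone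
Product: 14 target CNP0415009.1
Conditions: CF3CO2H/CH2Cl2 1:4, 0 °C; aq NaHCO3
Reagents that add atoms: none
Why: Acidolysis of the tert-butyl carbamate with loss of 2-methylpropene and CO2, conditions under which the amides, the aryl ether and the ketone persist and neither stereocentre is touched.

Compound list
1 | (E)-4-hydroxycinnamic acid | OC(=O)/C=C/c1ccc(O)cc1 | starting material
2 | N-succinimidyl (E)-4-hydroxycinnamate | O=C(/C=C/c1ccc(O)cc1)ON1C(=O)CCC1=O | intermediate
3 | N-succinimidyl (E)-4-(tert-butyldimethylsilyloxy)cinnamate | O=C(/C=C/c1ccc(O[Si](C)(C)C(C)(C)C)cc1)ON1C(=O)CCC1=O | intermediate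
4 | spermidine | NCCCCNCCCN | starting material
5 | 1-(4-aminobutyl)hexahydropyrimidine (N1,N4-methylene aminal of spermidine) | NCCCCN1CCCNC1 | intermediate
6 | (E)-N-[4-(hexahydropyrimidin-1-yl)butyl]-4-hydroxycinnamamide | O=C(/C=C/c1ccc(O)cc1)NCCCCN2CCCNC2 | intermediate
7 | N8-[(E)-4-hydroxycinnamoyl]spermidine | O=C(/C=C/c1ccc(O)cc1)NCCCCNCCCN | intermediate
8 | N8-[(E)-4-hydroxycinnamoyl]-N1-[(E)-4-(tert-butyldimethylsilyloxy)cinnamoyl]spermidine, N4–H (not isolated) | Oc1ccc(/C=C/C(=O)NCCCCNCCCNC(=O)/C=C/c2ccc(O[Si](C)(C)C(C)(C)C)cc2)cc1 | intermediate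
9 | N8-[(E)-4-hydroxycinnamoyl]-N1-[(E)-4-(tert-butyldimethylsilyloxy)cinnamoyl]-N4-Boc-spermidine | Oc1ccc(/C=C/C(=O)NCCCCN(C(=O)OC(C)(C)C)CCCNC(=O)/C=C/c2ccc(O[Si](C)(C)C(C)(C)C)cc2)cc1 | intermediate
10 | macrocyclic silyloxy dienone: 20-membered ring, cyclohexa-2,5-dienone whose C4 carries the 2-silyloxyaryl ring and the E-acrylamide, N4-Boc, prochiral (not isolated) | O=C1C=CC2(C=C1)/C=C/C(=O)NCCCCN(C(=O)OC(C)(C)C)CCCNC(=O)/C=C/c3ccc(O[Si](C)(C)C(C)(C)C)c2c3 | intermediate
11 | macrocyclic hydroxy dienone: as 10 with the free phenol (not isolated) | O=C1C=CC2(C=C1)/C=C/C(=O)NCCCCN(C(=O)OC(C)(C)C)CCCNC(=O)/C=C/c3ccc(O)c2c3 | intermediate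
12 | N-Boc macrocyclic enone: cis-fused dihydrobenzofuran on ring C, C1 ketone, C2=C3, C4 S, C5 R, both acrylamides E | O=C1C=C[C@]23/C=C/C(=O)NCCCCN(C(=O)OC(C)(C)C)CCCNC(=O)/C=C/c4ccc(c2c4)O[C@@H]3C1 | intermediate
13 | N-Boc macrocyclic ketone: as 12 with C2–C3 saturated, C4 S, C5 R | O=C1CC[C@]23/C=C/C(=O)NCCCCN(C(=O)OC(C)(C)C)CCCNC(=O)/C=C/c4ccc(c2c4)O[C@@H]3C1 | intermediate
14 | CNP0415009.1, C4 S, C5 R (4aR,9bS in dibenzofuran numbering), N4–H | O=C1CC[C@]23/C=C/C(=O)NCCCCNCCCNC(=O)/C=C/c4ccc(c2c4)O[C@@H]3C1 | target

Total step count: 9. Longest linear sequence: 7 steps (step 1 or step 3, then steps 4 to 9).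

Steps most likely to fail

1. Step 7.
- What may go wrong:
  - The weakly nucleophilic silyloxyarene may lose the race for the oxidised ring against solvent, trifluoroacetate or a second molecule.
  - Attack may go to the ortho carbon of the oxidised ring or come from the alkene of the other arm.
  - The silyl group may be lost early.
  - An uncatalysed ring closure, or binding of the thiourea to the amides of the substrate, may erode the enantiomeric purity.
- Fallback: known chemistry that sets out from 5 and comes back at 13, so that step 8 is bypassed as well. Ring C is built by a Diels–Alder reaction instead of by dearomatisation, and ring D is closed by a Heck reaction.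
- Chain: 5 is acylated at N8 with diethylphosphonoacetic acid (EDC·HCl, HOBt, CH2Cl2) to the phosphonoacetamide aminal F1. Malonic acid and pyridine as in step 5 give the phosphonoacetyl triamine F2. N-acryloyloxysuccinimide at −20 °C and then Boc2O, as in step 6, give the N1-acryloyl N4-Boc phosphonate F3.
- Core:
  - Commercial (5-bromo-2-methoxyphenyl)acetonitrile is reduced with i-Bu2AlH (toluene, −78 °C, acidic work-up) to the arylacetaldehyde F4.
  - Mannich-type α-methylenation (aq HCHO, pyrrolidine, propionic acid, i-PrOH) gives the 2-arylacrolein F5.
  - A Diels–Alder reaction with 1-(dimethylamino)-3-(tert-butyldimethylsilyloxy)buta-1,3-diene follows, under hydrogen-bond catalysis by a tetra(1-naphthyl)-TADDOL (toluene, −78 °C, enantiomer chosen for the R product). It gives the amino silyl enol ether cycloadduct F6.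
  - HF in MeCN converts F6 into the (R)-4-aryl-4-formylcyclohex-2-enone F7, in which C4 is set.
  - BBr3 (CH2Cl2, −78 to 0 °C, then aq NaHCO3) frees the phenol. It adds to the single enone carbon C5 on the face of the aryl group to give the cis-fused tricyclic keto aldehyde F8.
- Union: a Horner–Wadsworth–Emmons reaction of F8 with F3 under Masamune–Roush conditions (LiCl, DBU, MeCN) gives the E-acrylamide aryl bromide F9. A macrocyclising Heck reaction (Pd(OAc)2, P(o-tol)3, Et3N, MeCN, 80 °C, 1 mM) joins the aryl bromide to the terminal acrylamide and gives 13.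

2. Step 8.
- What may go wrong: a slow reduction under basic copper species may let the adduct re-open by retro-oxa-Michael and racemise through the dienone, and excess hydride may start to reduce the acrylamide alkenes.
- Fallback: it sets out from 12 and comes back at 13. A Luche 1,2-reduction (NaBH4, CeCl3·7H2O, MeOH, −78 °C) gives the macrocyclic allylic alcohol F10, either carbinol epimer serving. F10 has no carbonyl group in ring C and therefore cannot re-open. Redox isomerisation of the allylic alcohol ((C5Ph5)Ru(CO)2Cl, 5 mol%, t-BuOK, 5 mol%, toluene, rt) then shifts the hydrogens within ring C and gives 13 without an external hydride that could touch the amides.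

3. Step 6.
- What may go wrong: competing or double acylation at N4, and base-induced migration of the silyl group between the two phenol oxygens, which would blur the choice of the ring to be oxidised.
- Fallback: it sets out from 6 and comes back at 8. The second acyl group is put on before the aminal is opened, while N4 is still a tertiary aminal nitrogen and the ring N–H is the only nitrogen that can be acylated.
  - 6 and 3 (catalytic HOAt, CH2Cl2, rt) give the N1-acyl hexahydropyrimidine F11.
  - MeONH2·HCl (THF/MeOH, pH 4 to 5, rt) removes the methylene bridge by transoximation. Under these mildly acidic conditions the aryl silyl ether is stable and no phenoxide is present.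
  - This gives 8, which is treated with Boc2O as in the second half of step 6 to give 9.

Further compounds
F1 | step 7 | diethyl (2-{[4-(hexahydropyrimidin-1-yl)butyl]amino}-2-oxoethyl)phosphonate | CCOP(=O)(OCC)CC(=O)NCCCCN1CCCNC1
F2 | step 7 | N8-(diethylphosphonoacetyl)spermidine | CCOP(=O)(OCC)CC(=O)NCCCCNCCCN
F3 | step 7 | N8-(diethylphosphonoacetyl)-N1-acryloyl-N4-Boc-spermidine | CCOP(=O)(OCC)CC(=O)NCCCCN(C(=O)OC(C)(C)C)CCCNC(=O)C=C
F4 | step 7 | 2-(5-bromo-2-methoxyphenyl)acetaldehyde | O=CCc1cc(Br)ccc1OC
F5 | step 7 | 2-(5-bromo-2-methoxyphenyl)prop-2-enal | C=C(C=O)c1cc(Br)ccc1OC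
F6 | step 7 | 1-(5-bromo-2-methoxyphenyl)-2-(dimethylamino)-4-(tert-butyldimethylsilyloxy)cyclohex-3-ene-1-carbaldehyde, quaternary carbon as in F7, amino-bearing carbon lost in the next operation | CN(C)C1C=C(O[Si](C)(C)C(C)(C)C)CC[C@]1(C=O)c2cc(Br)ccc2OC
F7 | step 7 | (R)-1-(5-bromo-2-methoxyphenyl)-4-oxocyclohex-2-ene-1-carbaldehyde | O=C1CC[C@](C=O)(c2cc(Br)ccc2OC)C=C1
F8 | step 7 | (4aR,9bS)-8-bromo-3-oxo-1,2,3,4,4a,9b-hexahydrodibenzofuran-9b-carbaldehyde | O=C1CC[C@]2(C=O)c3cc(Br)ccc3O[C@@H]2C1
F9 | step 7 | open-chain E-acrylamide of the 8-bromo hexahydrodibenzofuran-3-one core (C4 S, C5 R) with N8 of N1-acryloyl-N4-Boc-spermidine | O=C1CC[C@]2(/C=C/C(=O)NCCCCN(C(=O)OC(C)(C)C)CCCNC(=O)C=C)c3cc(Br)ccc3O[C@@H]2C1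
F10 | step 8 | N-Boc macrocyclic allylic alcohol (C1 carbinol, either epimer; C2=C3; C4 and C5 as in 12) | OC1C=C[C@]23/C=C/C(=O)NCCCCN(C(=O)OC(C)(C)C)CCCNC(=O)/C=C/c4ccc(c2c4)O[C@@H]3C1
F11 | step 6 | (E)-N-(4-{3-[(E)-4-(tert-butyldimethylsilyloxy)cinnamoyl]hexahydropyrimidin-1-yl}butyl)-4-hydroxycinnamamide | Oc1ccc(/C=C/C(=O)NCCCCN2CCCN(C2)C(=O)/C=C/c3ccc(O[Si](C)(C)C(C)(C)C)cc3)cc1
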